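**Plan**

1. Numbering used here: bicyclo[3.3.1]nonane C1 (isobutyryl bridgehead), C2(=O), C3, C4(=O), C5 (geranyl bridgehead), C6, C7, C8 (CMe2), C9 (bridging C=O); C10 is the CH2 on C7; C11(H)–C12(Me2)–C13(H, i-Pr)–C14(H2) are the other cyclopentane carbons (C11 bonded to C10 and C3, C14 to C3).
2. Retrosynthetic cuts, in order: isopropyl ⇐ isopropenyl; C3–C11 and C12–C13 (one oxidative radical cascade from a bicyclic trione with C3 prenyl and endo C7 prenyl); C10–C11 (B-alkyl Suzuki on a C7 methylidene); C1–acyl; C5–C9 and C2–C3 (double Claisen condensation of an acyclic keto malonate); C5–C6, C5–geranyl and C3–C14 (alkylations of allyl acetoacetate); C7–C8 (cuprate addition).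
3. Enabling feature: the C9 ketone lies between the quaternary carbons C1 and C5, C1 carries both acyl carbons C9 and C2 (a malonyl carbon), and C5 and C3 are the two α-carbons of the C4 ketone. Ring B (C1–C8–C7–C6–C5–C9) and ring A (C1–C2–C3–C4–C5–C9) can therefore be closed from one open chain by two intramolecular C-acylations, the first forming C5–C9.
4. Forward order of rings: open chain → ring B (C5–C9) → ring A (C2–C3) in the same flask → the two seven-membered rings of the homoadamantane (C3–C11) → cyclopentane (C12–C13).
5. Stereochemistry: C1/C5 are locked cis by the bicycle and their absolute sense comes from a kinetic resolution with a chiral lithium amide during bridgehead acylation; C7 from exo-face hydroboration; C3, C11 and C13 from the cage-controlled radical cascade; the E-alkene from geranyl bromide.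

Key step: step 7

The chiral lithium amide is used in the configuration that deprotonates the enantiomer of 14 drawn below faster. Compounds 9–11 are racemic at one centre that is later lost or rebuilt; 12–14 are racemates drawn as the enantiomer carried forward.

**Step 1**
Reactants: 1 diethyl 2-(propan-2-ylidene)propanedioate; 2 isopropenylmagnesium bromide
Product: 3 diethyl 2-(2,3-dimethylbut-3-en-2-yl)propanedioate
Conditions: CuI (10 mol %), THF, −30 → 0 °C; then 1 M HCl
Reagents that add atoms: none
Why: Copper-catalysed conjugate (1,4-) addition of an alkenyl Grignard reagent to an alkylidene malonate should install the quaternary C8 next to the future C7 alkene; no stereocentre is formed.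

**Step 2**
Reactants: 3 diethyl 2-(2,3-dimethylbut-3-en-2-yl)propanedioate
Product: 4 diethyl 2-[3-(chloromethyl)-2-methylbut-3-en-2-yl]propanedioate
Conditions: N-chlorosuccinimide (1.1 equiv), PhSeCl (5 mol %), MeCN, 25 °C
Reagents that add atoms: N-chlorosuccinimide, O=C1CCC(=O)N1Cl
Why: Selenium-catalysed ene-type allylic chlorination should act on the only allylic C–H position (the vinylic methyl) and return the 1,1-disubstituted alkene by degenerate allyl transposition, while the hindered malonate C–H stays untouched in the absence of base.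

**Step 3**
Reactants: 5 prop-2-enyl 3-oxobutanoate (allyl acetoacetate); 6 1-bromo-3-methylbut-2-ene (prenyl bromide)
Product: 7 prop-2-enyl 7-methyl-3-oxooct-6-enoate
Conditions: NaH (1.1 equiv), THF, 0 °C; n-BuLi (1.05 equiv), 0 °C; then 6, 0 → 25 °C; 1 M HCl
Reagents that add atoms: none
Why: γ-Alkylation of the acetoacetate dianion (the terminal carbanion is the more nucleophilic site) with an allylic bromide puts the future C3 prenyl group in place; no stereocentre is formed.

**Step 4**
Reactants: 7 prop-2-enyl 7-methyl-3-oxooct-6-enoate; 8 (2E)-1-bromo-3,7-dimethylocta-2,6-diene (geranyl bromide)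
Product: 9 prop-2-enyl (4E)-5,9-dimethyl-2-(5-methylhex-4-enoyl)deca-4,8-dienoate (racemate)
Conditions: K2CO3, acetone, 50 °C
Reagents that add atoms: none
Why: C-Alkylation of a β-keto ester at its doubly activated carbon (future C5) by SN2 reaction with an allylic bromide should keep the E-alkene; the new centre is racemic and is rebuilt later.

**Step 5**
Reactants: 9 prop-2-enyl (4E)-5,9-dimethyl-2-(5-methylhex-4-enoyl)deca-4,8-dienoate; 4 diethyl 2-[3-(chloromethyl)-2-methylbut-3-en-2-yl]propanedioate
Product: 10 prop-2-enyl (4E)-2-[4,4-bis(ethoxycarbonyl)-3,3-dimethyl-2-methylidenebutyl]-5,9-dimethyl-2-(5-methylhex-4-enoyl)deca-4,8-dienoate (racemate)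
Conditions: NaH (1.0 equiv), NaI (10 mol %), THF/DMF 4:1, 0 → 45 °C
Reagents that add atoms: none
Why: A second C-alkylation of the β-keto ester (the more acidic C–H; the hindered malonate C–H of 4 stays protonated) creates a quaternary carbon that joins C6–C8 and C1 to C5, and SN2 and SN2′ attack on the symmetric allyl unit give the same product.

**Step 6**
Reactants: 10 the doubly alkylated allyl β-keto ester
Product: 11 diethyl 2-[(7E)-2,8,12-trimethyl-3-methylidene-5-(5-methylhex-4-enoyl)trideca-7,11-dien-2-yl]propanedioate (racemate)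
Conditions: Pd(PPh3)4 (3 mol %), morpholine (3 equiv), THF, 25 °C
Reagents that add atoms: none
Why: Palladium-catalysed deallylation–decarboxylation of an allyl β-keto ester (Tsuji–Trost-type, with morpholine as allyl acceptor) should unveil the C4 ketone with H at C5 under neutral conditions that spare the ethyl esters and all alkenes.

**Step 7**
Reactants: 11 the acyclic keto malonate
Product: 13 racemic bicyclic trione enol (5-geranyl-4-hydroxy-8,8-dimethyl-7-methylidene-3-prenylbicyclo[3.3.1]non-3-ene-2,9-dione), via ring-B keto ester 12 (not isolated)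
Conditions: KOt-Bu (4 equiv), THF, 0 → 60 °C; then 1 M HCl
Reagents that add atoms: none
Why: After sacrificial deprotonation of the malonate, the equilibrating potassium enolate at the geranyl-bearing α-carbon C5 of the ketone adds to one malonate ester carbonyl (C9) and ethoxide leaves, and the β-keto ester 12 so formed undergoes a second Claisen closure from the other α-carbon C3 onto the remaining ester (C2). The closest known reaction type is the ketone–malonate Dieckmann condensation that makes dimedone, together with the Dieckmann closures used for bicyclo[3.3.1]nonane-2,4,9-triones. Ring B closes 6-(enolexo)-exo-trig by the C5–C9 bond and ring A closes 6-(enolendo)-exo-trig by the C2–C3 bond across the 1,3-diaxial positions of ring B. C5 is formed without control (racemate), and C1 is an epimerisable β-keto ester centre that is fixed relative to C5 because only the cis-diaxial arrangement of the two acyl arms can bridge. The step needs the C5 enolate to win over the C3 enolate in the first closure and condensation to win over retro-Claisen cleavage: the C3 enolate could only close an eight-membered ring, all proton transfers are reversible, and the sequence ends in the strongly stabilised vinylogous carboxylate of 13, which should act as the thermodynamic sink.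

**Step 8**
Reactants: 13 racemic bicyclic trione enol
Product: 14 racemic 5-geranyl-4-methoxy-8,8-dimethyl-7-methylidene-3-prenylbicyclo[3.3.1]non-3-ene-2,9-dione
Conditions: trimethylsilyldiazomethane, MeOH/toluene 1:4, 0 °C
Reagents that add atoms: trimethylsilyldiazomethane, C[Si](C)(C)C=[N+]=[N-]
Why: O-Methylation of the vinylogous acid by a diazoalkane; the 4-methoxy isomer, in which C1–H lies between the C2 and C9 carbonyl groups, is carried on, and the 2-methoxy isomer would be hydrolysed back to 13 with aqueous HCl.

**Step 9**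
Reactants: 14 racemic methyl enol ether; 15 2-methylpropanoyl chloride (isobutyryl chloride)
Product: 16 5-geranyl-4-methoxy-8,8-dimethyl-7-methylidene-1-(2-methylpropanoyl)-3-prenylbicyclo[3.3.1]non-3-ene-2,9-dione (single enantiomer with bridgeheads as in 22)
Conditions: C₂-symmetric lithium bis(1-phenylethyl)amide (0.55 equiv, from the amine and n-BuLi; enantiomer giving the drawn configuration of 16), LiCl, THF, −78 °C; then 15, −78 °C
Reagents that add atoms: none
Why: Bridgehead deprotonation of a bicyclo[3.3.1]nonane trione enol ether by a lithium amide followed by C-acylation; the chiral amide should deprotonate one enantiomer of 14 faster (kinetic resolution), so that 16 arises from the matched enantiomer and the unreacted antipode of 14 is removed by chromatography.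

**Step 10**
Reactants: 16 the C1-acylated methylidene compound; 17 1-bromo-2-methylprop-1-ene
Product: 19 5-geranyl-4-methoxy-8,8-dimethyl-1-(2-methylpropanoyl)-3,7-diprenylbicyclo[3.3.1]non-3-ene-2,9-dione with the C7 prenyl group endo (syn to the C2–C4 bridge), via B-alkyl-9-BBN adduct 18 (not isolated)
Conditions: 9-BBN (1.5 equiv), THF, 25 °C; then Pd(dppf)Cl2 (5 mol %), AsPh3, Cs2CO3, 17, DMF/H2O, 25 → 40 °C
Reagents that add atoms: none
Why: Hydroboration with 9-BBN should select the 1,1-disubstituted C7 methylidene over the three trisubstituted alkenes and deliver hydrogen to C7 from the open exo face (the endo face is covered by ring A), so that the CH2–B arm is endo; B-alkyl Suzuki–Miyaura coupling with the alkenyl bromide then completes the endo prenyl group.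

**Step 11**
Reactants: 19 the endo-prenyl methyl enol ether
Product: 20 5-geranyl-4-hydroxy-8,8-dimethyl-1-(2-methylpropanoyl)-3,7-diprenylbicyclo[3.3.1]non-3-ene-2,9-dione (7-endo; enol form of the trione)
Conditions: LiCl (10 equiv), DMSO, 120 °C; then 1 M HCl
Reagents that add atoms: none
Why: Nucleophilic demethylation (SN2 attack of chloride on the O-methyl group of the vinylogous ester) should free the enolised 2,4-diketone needed for oxidation without touching the hindered tricarbonyl unit at C1.

**Step 12**
Reactants: 20 the free enol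
Product: 21 the caged tetraketone with prop-1-en-2-yl at C13 (all other atoms and stereocentres as in 22)
Conditions: Mn(OAc)3·2H2O (2.2 equiv), Cu(OAc)2·H2O (1.0 equiv), degassed AcOH, 25 °C
Reagents that add atoms: none
Why: Oxidative radical cyclisation of a 1,3-dicarbonyl compound: the C3 radical should add 7-exo-trig to C11 of the endo C7 prenyl group (which alone can reach the lower lobe at C3, fixing C3 and closing the homoadamantane with C12 on the C2 side as in the natural series), the tertiary C12 radical should close 5-exo-trig onto C13 of the C3 prenyl group with its C(CH3)2 terminus turned away from the cage (isopropenyl on the cyclopentane face that carries H at C11), and divalent copper should oxidise the last radical to the isopropenyl group.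

**Step 13**
Reactants: 21 the isopropenyl cage compound
Product: 22 the target CNP0379246.1
Conditions: H2 (1 atm), RhCl(PPh3)3 (10 mol %), benzene/EtOH 1:1, 25 °C
Reagents that add atoms: none
Why: Homogeneous hydrogenation with RhCl(PPh3)3 should reduce the 1,1-disubstituted isopropenyl alkene and leave the two trisubstituted geranyl alkenes; no stereocentre is formed.

**Compound list**

1 | diethyl 2-(propan-2-ylidene)propanedioate | CCOC(=O)C(=C(C)C)C(=O)OCC | starting material
2 | isopropenylmagnesium bromide | CC(=C)[Mg]Br | starting material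
3 | diethyl 2-(2,3-dimethylbut-3-en-2-yl)propanedioate | CCOC(=O)C(C(=O)OCC)C(C)(C)C(C)=C | intermediate
4 | diethyl 2-[3-(chloromethyl)-2-methylbut-3-en-2-yl]propanedioate | CCOC(=O)C(C(=O)OCC)C(C)(C)C(=C)CCl | intermediate
5 | prop-2-enyl 3-oxobutanoate | CC(=O)CC(=O)OCC=C | starting material
6 | 1-bromo-3-methylbut-2-ene | CC(C)=CCBr | starting material
7 | prop-2-enyl 7-methyl-3-oxooct-6-enoate | CC(C)=CCCC(=O)CC(=O)OCC=C | intermediate
8 | (2E)-1-bromo-3,7-dimethylocta-2,6-diene | CC(C)=CCC/C(C)=C/CBr | starting material
9 | prop-2-enyl (4E)-5,9-dimethyl-2-(5-methylhex-4-enoyl)deca-4,8-dienoate, racemate | CC(C)=CCC/C(C)=C/CC(C(=O)CCC=C(C)C)C(=O)OCC=C | intermediate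
10 | prop-2-enyl (4E)-2-[4,4-bis(ethoxycarbonyl)-3,3-dimethyl-2-methylidenebutyl]-5,9-dimethyl-2-(5-methylhex-4-enoyl)deca-4,8-dienoate, racemate | CC(C)=CCC/C(C)=C/CC(CC(=C)C(C)(C)C(C(=O)OCC)C(=O)OCC)(C(=O)CCC=C(C)C)C(=O)OCC=C | intermediate
11 | diethyl 2-[(7E)-2,8,12-trimethyl-3-methylidene-5-(5-methylhex-4-enoyl)trideca-7,11-dien-2-yl]propanedioate, racemate | CC(C)=CCC/C(C)=C/CC(CC(=C)C(C)(C)C(C(=O)OCC)C(=O)OCC)C(=O)CCC=C(C)C | intermediate
12 | ethyl 3-[(2E)-3,7-dimethylocta-2,6-dienyl]-6,6-dimethyl-5-methylidene-3-(5-methylhex-4-enoyl)-2-oxocyclohexane-1-carboxylate, racemate, epimers at the ester carbon, not isolated | CC(C)=CCC/C(C)=C/C[C@]1(C(=O)CCC=C(C)C)CC(=C)C(C)(C)C(C(=O)OCC)C1=O | intermediate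
13 | 5-[(2E)-3,7-dimethylocta-2,6-dienyl]-4-hydroxy-8,8-dimethyl-7-methylidene-3-(3-methylbut-2-enyl)bicyclo[3.3.1]non-3-ene-2,9-dione, racemate, enol form of the 2,4,9-trione | CC(C)=CCC/C(C)=C/C[C@@]12CC(=C)C(C)(C)[C@H](C2=O)C(=O)C(CC=C(C)C)=C1O | intermediate
14 | 5-[(2E)-3,7-dimethylocta-2,6-dienyl]-4-methoxy-8,8-dimethyl-7-methylidene-3-(3-methylbut-2-enyl)bicyclo[3.3.1]non-3-ene-2,9-dione, racemate | CC(C)=CCC/C(C)=C/C[C@@]12CC(=C)C(C)(C)[C@H](C2=O)C(=O)C(CC=C(C)C)=C1OC | intermediate
15 | 2-methylpropanoyl chloride | CC(C)C(Cl)=O | starting material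
16 | 5-[(2E)-3,7-dimethylocta-2,6-dienyl]-4-methoxy-8,8-dimethyl-7-methylidene-3-(3-methylbut-2-enyl)-1-(2-methylpropanoyl)bicyclo[3.3.1]non-3-ene-2,9-dione, single enantiomer, bridgeheads as in 22 | CC(C)=CCC/C(C)=C/C[C@@]12CC(=C)C(C)(C)[C@](C(=O)C(C)C)(C2=O)C(=O)C(CC=C(C)C)=C1OC | intermediate
17 | 1-bromo-2-methylprop-1-ene | CC(C)=CBr | starting material
18 | 7-endo-[(9-borabicyclo[3.3.1]nonan-9-yl)methyl] analogue of 16 (C7–H exo), not isolated | CC(C)=CCC/C(C)=C/C[C@@]12C[C@@H](CB3C4CCCC3CCC4)C(C)(C)[C@](C(=O)C(C)C)(C2=O)C(=O)C(CC=C(C)C)=C1OC | intermediate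
19 | 5-[(2E)-3,7-dimethylocta-2,6-dienyl]-4-methoxy-8,8-dimethyl-3,7-bis(3-methylbut-2-enyl)-1-(2-methylpropanoyl)bicyclo[3.3.1]non-3-ene-2,9-dione, C7 side chain endo | CC(C)=CCC/C(C)=C/C[C@@]12C[C@@H](CC=C(C)C)C(C)(C)[C@](C(=O)C(C)C)(C2=O)C(=O)C(CC=C(C)C)=C1OC | intermediate
20 | 5-[(2E)-3,7-dimethylocta-2,6-dienyl]-4-hydroxy-8,8-dimethyl-3,7-bis(3-methylbut-2-enyl)-1-(2-methylpropanoyl)bicyclo[3.3.1]non-3-ene-2,9-dione, C7 side chain endo, enol form of the trione | CC(C)=CCC/C(C)=C/C[C@@]12C[C@@H](CC=C(C)C)C(C)(C)[C@](C(=O)C(C)C)(C2=O)C(=O)C(CC=C(C)C)=C1O | intermediate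
21 | caged tetraketone identical with 22 except for prop-1-en-2-yl in place of propan-2-yl at C13 | CC(C)=CCC/C(C)=C/C[C@@]12C[C@H]3C[C@@H]4C(C)(C)[C@@H](C(C)=C)C[C@]4(C1=O)C(=O)[C@@](C(=O)C(C)C)(C2=O)C3(C)C | intermediate
22 | CNP0379246.1: homoadamantane-type tetraketone with 1-(2-methylpropanoyl), 5-geranyl, 8,8-dimethyl and a cyclopentane (C3, C11, C12 gem-dimethyl, C13 isopropyl, C14) fused on C3–C11 | CC(C)=CCC/C(C)=C/C[C@@]12C[C@H]3C[C@@H]4C(C)(C)[C@@H](C(C)C)C[C@]4(C1=O)C(=O)[C@@](C(=O)C(C)C)(C2=O)C3(C)C | target

**Step count and risks**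

Total steps: 13. Longest linear sequence: 11 steps (5 → 22 through steps 3–13, or 1 → 22 through steps 1, 2 and 5–13).

Most likely to fail:

1. Step 7. What may go wrong: slow C-acylation by a tertiary enolate on a deprotonated malonate, drift of the enolate equilibrium to the unproductive C3 side, and retro-Claisen opening of the non-enolisable 1,3-diketone by alkoxide before ring A closes. Fallback, setting out from 7: the two acylations are separated so that the first gives an enolisable product. Compound 7 is alkylated with 4 (NaH, NaI, THF/DMF) to prop-2-enyl 2-[4,4-bis(ethoxycarbonyl)-3,3-dimethyl-2-methylidenebutyl]-7-methyl-3-oxooct-6-enoate F1. Pd(PPh3)4 and morpholine then give diethyl 2-(2,10-dimethyl-3-methylidene-6-oxoundec-9-en-2-yl)propanedioate F2. NaOEt in EtOH at reflux (the Dieckmann conditions of the dimedone synthesis) closes ring B at C5–C9 to ethyl 6,6-dimethyl-5-methylidene-3-(5-methylhex-4-enoyl)-2-oxocyclohexane-1-carboxylate F3, whose 1,3-diketone enolate drives the closure. C-Geranylation of the 1,3-diketone carbon of F3 with 8 (K2CO3, acetone) gives 12, now isolated, and KOt-Bu in THF closes ring A, so the route is rejoined at 13.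

2. Step 9. What may go wrong: proton return or O-acylation at the hindered bridgehead carbanion next to C8, and too little discrimination between the enantiomers by the chiral amide at the conversion needed. Fallback, setting out from 14: the resolution is decoupled from the slow acylation. The same chiral lithium amide is used at −100 °C and the bridgehead anion is trapped with iodine, which should give 5-geranyl-1-iodo-4-methoxy-8,8-dimethyl-7-methylidene-3-prenylbicyclo[3.3.1]non-3-ene-2,9-dione F4. Iodine–magnesium exchange with i-PrMgCl·LiCl and addition to 2-methylpropanal give the 1-(1-hydroxy-2-methylpropyl) carbinol F5 as a mixture of carbinol epimers. Oxidation with the periodinane 1,1,1-triacetoxy-1,1-dihydro-1,2-benziodoxol-3(1H)-one returns to the route at 16.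

3. Step 12. What may go wrong: poor facial selectivity when the C7 prenyl alkene adds to the C3 radical (wrong configuration at C11), and oxidation of the C12 radical by the metal salts before the five-membered ring closes. Fallback, setting out from 20: the cascade is run reductively and without metal oxidants. Chlorination at C3 with N-chlorosuccinimide (CH2Cl2, 0 °C) gives 3-chloro-5-geranyl-8,8-dimethyl-1-(2-methylpropanoyl)-3,7-diprenylbicyclo[3.3.1]nonane-2,4,9-trione F6 (C7 prenyl endo). Chlorine abstraction with (Me3Si)3SiH and Et3B/air in toluene at −20 °C starts the same 7-exo/5-exo sequence at low temperature and ends it by hydrogen transfer to the last radical. This gives the isopropyl group directly and comes back to the route at 22, so step 13 is not needed.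

**Further compounds**

F1 | step 7 | prop-2-enyl 2-[4,4-bis(ethoxycarbonyl)-3,3-dimethyl-2-methylidenebutyl]-7-methyl-3-oxooct-6-enoate, racemate | CC(C)=CCCC(=O)C(CC(=C)C(C)(C)C(C(=O)OCC)C(=O)OCC)C(=O)OCC=C
F2 | step 7 | diethyl 2-(2,10-dimethyl-3-methylidene-6-oxoundec-9-en-2-yl)propanedioate | CCOC(=O)C(C(=O)OCC)C(C)(C)C(=C)CCC(=O)CCC=C(C)C
F3 | step 7 | ethyl 6,6-dimethyl-5-methylidene-3-(5-methylhex-4-enoyl)-2-oxocyclohexane-1-carboxylate, mixture of epimers and enol forms | CCOC(=O)C1C(=O)C(C(=O)CCC=C(C)C)CC(=C)C1(C)C
F4 | step 9 | 5-[(2E)-3,7-dimethylocta-2,6-dienyl]-1-iodo-4-methoxy-8,8-dimethyl-7-methylidene-3-(3-methylbut-2-enyl)bicyclo[3.3.1]non-3-ene-2,9-dione, bridgeheads as in 16 | CC(C)=CCC/C(C)=C/C[C@@]12CC(=C)C(C)(C)[C@](I)(C2=O)C(=O)C(CC=C(C)C)=C1OC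
F5 | step 9 | 1-(1-hydroxy-2-methylpropyl) analogue of 16, carbinol epimers | CC(C)=CCC/C(C)=C/C[C@@]12CC(=C)C(C)(C)[C@](C(O)C(C)C)(C2=O)C(=O)C(CC=C(C)C)=C1OC
F6 | step 12 | 3-chloro-5-[(2E)-3,7-dimethylocta-2,6-dienyl]-8,8-dimethyl-3,7-bis(3-methylbut-2-enyl)-1-(2-methylpropanoyl)bicyclo[3.3.1]nonane-2,4,9-trione, C7 side chain endo, C3 epimers | CC(C)=CCC/C(C)=C/C[C@@]12C[C@@H](CC=C(C)C)C(C)(C)[C@](C(=O)C(C)C)(C2=O)C(=O)C(Cl)(CC=C(C)C)C1=O
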